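**Retrosynthetic overview** (side chain numbered from the exocyclic CH2= as C1; the ring is attached at C2)
1. Last step: the C13–C14 bond is made by a Cu-catalysed SN2 coupling, with inversion at C14, of a C22 primary Grignard reagent (ring, all three C=C, C10 centre) with a C13 (2R)-secondary tosylate (C18 centre); the product is the target itself.
2. Enabling feature: C14 is a CH(CH3) flanked on both sides by three unbranched CH2 groups (methyl centres C10/C14/C18 are 1,5-spaced), so the electrophile is an unhindered methyl carbinyl tosylate and the nucleophile a γ-unbranched primary carbanion. The only functional groups (exocyclic C1=C2, the (Z)-C5=C6 and the C=C of the 4-methylcyclohex-3-enyl ring) tolerate RMgX and lie at least six saturated carbons from C13.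
3. C13 tosylate: (S)-citronellyl bromide (C18) → hydrogenation → Grignard opening of (R)-propylene oxide (C15–C16 bond; C14–O centre, later inverted) → tosylation.
4. C22 chloride: 10-lithio-(R)-limonene + (Z)-allylic bromide (C3–C4 bond). The bromide comes from (S)-citronellyl bromide (C10) by ozonolysis, chlorination and Z-selective alkylation of the prenol dianion (C7–C8 bond, Z-C5=C6).
5. No ring is formed in the route: the cyclohexene ring and its (R) centre are bought as (R)-limonene; all four stereocentres come from the chiral pool, C14 with inversion.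

Key step: step 9

Remark: the SMILES is read as (5Z) at the chain C5=C6 (C4 and C7 cis) and as 4R (ring), 10S, 14S, 18S; the chiral starting materials are assumed to be enantiopure.

**Step 1**
Reactants: 1 (S)-citronellyl bromide
Product: 2 (S)-1-bromo-3,7-dimethyloctane
Conditions: H2 (1 atm), PtO2 (cat.), EtOAc, rt
Reagents that add atoms: none
Why: Heterogeneous hydrogenation over Adams catalyst saturates the trisubstituted C=C without alkene migration toward the remote C3 stereocentre and should leave the primary C–Br bond intact under neutral conditions.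

**Step 2**
Reactants: 2 (S)-1-bromo-3,7-dimethyloctane; 3 (R)-propylene oxide
Product: 5 (2R,6S)-6,10-dimethylundecan-2-ol, via (S)-3,7-dimethyloctylmagnesium bromide 4 (not isolated)
Conditions: Mg, THF, rt → 40 °C; then CuI (10 mol %), 3 (1.2 equiv), −30 → 0 °C
Reagents that add atoms: none
Why: Cu-catalysed Grignard opening of a terminal epoxide occurs by SN2 attack at the unsubstituted CH2, so the C–O stereocentre of 3 is carried unchanged into the (2R)-carbinol.

**Step 3**
Reactants: 5 (2R,6S)-6,10-dimethylundecan-2-ol
Product: 6 (2R,6S)-6,10-dimethylundecan-2-yl 4-methylbenzenesulfonate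
Conditions: TsCl, pyridine, DMAP (cat.), CH2Cl2, 0 °C → rt
Reagents that add atoms: p-toluenesulfonyl chloride, Cc1ccc(cc1)S(=O)(=O)Cl
Why: O-Sulfonylation forms only the O–S bond, so C2 keeps its (R) configuration and becomes the leaving-group carbon for the key step.

**Step 4**
Reactants: 1 (S)-citronellyl bromide
Product: 8 (S)-6-bromo-4-methylhexan-1-ol, via (S)-6-bromo-4-methylhexanal 7 (not isolated)
Conditions: O3, CH2Cl2–MeOH, −78 °C; then NaBH4, −78 °C → rt
Reagents that add atoms: ozone, [O-][O+]=O
Why: Ozonolysis with reductive borohydride work-up cleaves the only C=C to the primary alcohol and touches neither the primary bromide nor the stereocentre.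

**Step 5**
Reactants: 8 (S)-6-bromo-4-methylhexan-1-ol
Product: 9 (S)-1-bromo-6-chloro-3-methylhexane
Conditions: PPh3, NCS, CH2Cl2, 0 °C; then 8, 0 °C → rt
Reagents that add atoms: N-chlorosuccinimide, ClN1C(=O)CCC1=O
Why: Appel-type chlorination (SN2 at the primary carbinol carbon) gives a primary chloride that should stay inert through steps 6–8 while the bromide remains the reactive site.

**Step 6**
Reactants: 10 3-methylbut-2-en-1-ol (prenol); 9 (S)-1-bromo-6-chloro-3-methylhexane
Product: 12 (2Z,7R)-10-chloro-3,7-dimethyldec-2-en-1-ol, via prenol O,C-dilithio dianion 11 (not isolated)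
Conditions: 10 (1.3 equiv), n-BuLi (2.1 equiv per 10), TMEDA, Et2O–hexane, 0 °C → rt; then 9, THF, −78 → 0 °C
Reagents that add atoms: none
Why: Alkoxide-directed allylic lithiation takes place at the methyl group cis to CH2OLi, and this dianion alkylation at the terminal carbanion carbon by the C–Br bond of 9 (faster than C–Cl) places the new chain cis to CH2OH, which is the (2Z) geometry; the stereocentre is a spectator (its descriptor becomes R only through CIP priorities).

**Step 7**
Reactants: 12 (2Z,7R)-10-chloro-3,7-dimethyldec-2-en-1-ol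
Product: 13 (2Z,7R)-1-bromo-10-chloro-3,7-dimethyldec-2-ene
Conditions: PBr3 (0.4 equiv), pyridine (cat.), Et2O, −10 °C
Reagents that add atoms: phosphorus tribromide, BrP(Br)Br
Why: Low-temperature PBr3 bromination of a primary allylic alcohol proceeds by SN2 at the CH2 carbon, as in the nerol to neryl bromide conversion, and should keep the Z geometry and the alkyl chloride.

**Step 8**
Reactants: 14 (R)-limonene; 13 (2Z,7R)-1-bromo-10-chloro-3,7-dimethyldec-2-ene
Product: 16 (4R)-4-[(5Z,10R)-13-chloro-6,10-dimethyltrideca-1,5-dien-2-yl]-1-methylcyclohex-1-ene, via 10-lithiolimonene 15 (not isolated)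
Conditions: 14 (2 equiv), n-BuLi (1.2 equiv), TMEDA, rt; then 13 (1.0 equiv), THF, −78 → 0 °C
Reagents that add atoms: none
Why: TMEDA-assisted allylic lithiation of limonene occurs at the isopropenyl methyl (C10) to give a 2-substituted allyllithium with two equivalent termini, which should displace the primary allylic bromide by SN2 (the γ-carbon is fully substituted) faster than the alkyl chloride; the ring stereocentre is not deprotonated and the Z-alkene is not touched.

**Step 9**
Reactants: 16 (4R)-4-[(5Z,10R)-13-chloro-6,10-dimethyltrideca-1,5-dien-2-yl]-1-methylcyclohex-1-ene; 6 (2R,6S)-6,10-dimethylundecan-2-yl 4-methylbenzenesulfonate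
Product: 18 (4R)-1-methyl-4-[(5Z,10S,14S,18S)-6,10,14,18,22-pentamethyltricosa-1,5-dien-2-yl]cyclohex-1-ene, via C22 alkylmagnesium chloride 17 (not isolated)
Conditions: Mg (I2-activated), THF, 50 °C; then 6 (0.8 equiv), CuI (10 mol %), TMEDA (20 mol %), LiOMe (1 equiv, additive), THF, 0 °C
Reagents that add atoms: none
Why: Magnesium inserts into the primary C–Cl bond of 16 (the three unactivated C=C bonds are inert and the nearest is six saturated carbons from the carbanion, so no cyclization can compete), and Grignard reagent 17 transmetalates to a TMEDA/alkoxide-stabilised alkylcuprate that attacks C2 of tosylate 6 from the back side (SN2-type oxidative addition) and then reductively eliminates the C13–C14 bond. The closest known reaction type is the copper-catalysed cross-coupling of unactivated secondary alkyl tosylates with alkyl Grignard reagents (CuI/TMEDA/LiOMe), which is stereospecific with inversion. No ring is closed in this step. The one new stereocentre, C14, is controlled by the (2R) carbinol carbon of 6 (bought as (R)-propylene oxide): Walden inversion converts it into the (14S) centre, while C10, C18 and ring C4 are spectators that cannot epimerise under these conditions. The selectivity needed is substitution over E2/β-hydride elimination of the secondary tosylate and over Grignard homocoupling; it should be secured by the substrate (a methyl carbinyl tosylate with only unbranched CH2 groups at the β-positions and an unbranched primary nucleophile) and by the low temperature. In this single operation the C22 and C13 halves are joined, the last stereocentre is set and the unprotected hydrocarbon target is obtained with no later step.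

**Compound list**
1 | (S)-citronellyl bromide [(6S)-8-bromo-2,6-dimethyloct-2-ene] | BrCC[C@@H](C)CCC=C(C)C | starting material
2 | (S)-1-bromo-3,7-dimethyloctane | BrCC[C@@H](C)CCCC(C)C | intermediate
3 | (R)-propylene oxide [(R)-2-methyloxirane] | C[C@@H]1CO1 | starting material
4 | (S)-3,7-dimethyloctylmagnesium bromide | Br[Mg]CC[C@@H](C)CCCC(C)C | intermediate
5 | (2R,6S)-6,10-dimethylundecan-2-ol | C[C@@H](O)CCC[C@@H](C)CCCC(C)C | intermediate
6 | (2R,6S)-6,10-dimethylundecan-2-yl 4-methylbenzenesulfonate | Cc1ccc(cc1)S(=O)(=O)O[C@H](C)CCC[C@@H](C)CCCC(C)C | intermediate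
7 | (S)-6-bromo-4-methylhexanal | BrCC[C@@H](C)CCC=O | intermediate
8 | (S)-6-bromo-4-methylhexan-1-ol | BrCC[C@@H](C)CCCO | intermediate
9 | (S)-1-bromo-6-chloro-3-methylhexane | BrCC[C@@H](C)CCCCl | intermediate
10 | 3-methylbut-2-en-1-ol (prenol) | CC(C)=CCO | starting material
11 | prenol O,C-dilithio dianion [lithium (Z)-4-lithio-3-methylbut-2-en-1-olate] | [Li]OC/C=C(/C)C[Li] | intermediate
12 | (2Z,7R)-10-chloro-3,7-dimethyldec-2-en-1-ol | OC/C=C(/C)CCC[C@@H](C)CCCCl | intermediate
13 | (2Z,7R)-1-bromo-10-chloro-3,7-dimethyldec-2-ene | BrC/C=C(/C)CCC[C@@H](C)CCCCl | intermediate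
14 | (R)-limonene | CC(=C)[C@H]1CC=C(C)CC1 | starting material
15 | 10-lithiolimonene {[(R)-2-(4-methylcyclohex-3-en-1-yl)prop-2-en-1-yl]lithium} | [Li]CC(=C)[C@H]1CC=C(C)CC1 | intermediate
16 | (4R)-4-[(5Z,10R)-13-chloro-6,10-dimethyltrideca-1,5-dien-2-yl]-1-methylcyclohex-1-ene | C=C(CC/C=C(/C)CCC[C@@H](C)CCCCl)[C@H]1CC=C(C)CC1 | intermediate
17 | [(4R,8Z)-4,8-dimethyl-12-[(1R)-4-methylcyclohex-3-en-1-yl]trideca-8,12-dien-1-yl]magnesium chloride | C=C(CC/C=C(/C)CCC[C@@H](C)CCC[Mg]Cl)[C@H]1CC=C(C)CC1 | intermediate
18 | (4R)-1-methyl-4-[(5Z,10S,14S,18S)-6,10,14,18,22-pentamethyltricosa-1,5-dien-2-yl]cyclohex-1-ene | C=C(CC/C=C(/C)CCC[C@@H](C)CCC[C@@H](C)CCC[C@@H](C)CCCC(C)C)[C@H]1CC=C(C)CC1 | target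

**Total step count:** 9
**Longest linear sequence:** 6 steps (steps 4–9, from 1)

**Steps most likely to fail**

1. Step 9. The secondary tosylate may undergo E2 or β-hydride elimination instead of substitution, inversion may be incomplete if a radical pathway intervenes, and the Grignard reagent may homocouple. The fallback sets out from 16 (through its Grignard reagent 17) and comes back at 18. The C13–C14 bond would be made at an activated secondary carbon instead: 17 is coupled under ZnCl2 catalysis (THF, 0 °C) with tert-butyl (R)-2-(trifluoromethylsulfonyloxy)propanoate F1 (from commercial tert-butyl (R)-lactate, Tf2O, 2,6-lutidine). This SN2 displacement with inversion should give tert-butyl (2R,6S,10Z)-2,6,10-trimethyl-14-[(1R)-4-methylcyclohex-3-en-1-yl]pentadeca-10,14-dienoate F2. LiAlH4 (Et2O, 0 °C) should reduce it to the primary alcohol (2R,6S,10Z)-2,6,10-trimethyl-14-[(1R)-4-methylcyclohex-3-en-1-yl]pentadeca-10,14-dien-1-ol F3, and TsCl/pyridine should give its tosylate F4. A Li2CuCl4-catalysed primary–primary coupling of F4 with Grignard reagent 4 (THF, −78 °C → rt; no stereocentre involved) should then give 18.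

2. Step 6. The dianion may react through its internal carbon (branched isomer), the Z geometry may erode by equilibration of the allyl anion, and substitution at the C–Cl bond may compete. The fallback sets out from 9 and comes back at 12. Lithiated 1-(trimethylsilyl)propyne (n-BuLi, THF, −78 °C) is alkylated by the bromide of 9 to give (R)-(9-chloro-6-methylnon-1-yn-1-yl)trimethylsilane F5. K2CO3/MeOH should give (R)-9-chloro-6-methylnon-1-yne F6, and n-BuLi followed by methyl chloroformate methyl (R)-10-chloro-7-methyldec-2-ynoate F7. Syn addition of Me2CuLi (THF, −78 °C, cold protonation) should give methyl (2Z,7R)-10-chloro-3,7-dimethyldec-2-enoate F8, with the ester and the chain cis. DIBAL-H (CH2Cl2, −78 °C) should then give 12.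

3. Step 8. The allyllithium may attack the allylic bromide in the SN2′ sense, halogen–metal exchange may lead to homocoupling, and metalation of limonene may be incomplete or not fully selective for C10. The fallback sets out from 14 (and uses 13) and comes back at 16; the allyl anion is replaced by a ketone enolate. Catalytic OsO4/NMO should dihydroxylate the less hindered 1,1-disubstituted C=C of 14 to 2-[(1R)-4-methylcyclohex-3-en-1-yl]propane-1,2-diol F9 (both C2 epimers), and NaIO4 should cleave it to 1-[(1R)-4-methylcyclohex-3-en-1-yl]ethan-1-one F10. The kinetic CH3-side lithium enolate (LDA, THF, −78 °C) is C-alkylated by 13 at its primary allylic carbon to give (4Z,9R)-12-chloro-5,9-dimethyl-1-[(1R)-4-methylcyclohex-3-en-1-yl]dodec-4-en-1-one F11. Wittig methylenation (Ph3P=CH2, THF, −78 → 0 °C) should then install the exocyclic methylene and give 16.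

**Further compounds**
F1 | step 9 | tert-butyl (R)-2-(trifluoromethylsulfonyloxy)propanoate | C[C@@H](OS(=O)(=O)C(F)(F)F)C(=O)OC(C)(C)C
F2 | step 9 | tert-butyl (2R,6S,10Z)-2,6,10-trimethyl-14-[(1R)-4-methylcyclohex-3-en-1-yl]pentadeca-10,14-dienoate | C=C(CC/C=C(/C)CCC[C@@H](C)CCC[C@@H](C)C(=O)OC(C)(C)C)[C@H]1CC=C(C)CC1
F3 | step 9 | (2R,6S,10Z)-2,6,10-trimethyl-14-[(1R)-4-methylcyclohex-3-en-1-yl]pentadeca-10,14-dien-1-ol | C=C(CC/C=C(/C)CCC[C@@H](C)CCC[C@@H](C)CO)[C@H]1CC=C(C)CC1
F4 | step 9 | (2R,6S,10Z)-2,6,10-trimethyl-14-[(1R)-4-methylcyclohex-3-en-1-yl]pentadeca-10,14-dien-1-yl 4-methylbenzenesulfonate | C=C(CC/C=C(/C)CCC[C@@H](C)CCC[C@@H](C)COS(=O)(=O)c1ccc(C)cc1)[C@H]1CC=C(C)CC1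
F5 | step 6 | (R)-(9-chloro-6-methylnon-1-yn-1-yl)trimethylsilane | C[Si](C)(C)C#CCCC[C@@H](C)CCCCl
F6 | step 6 | (R)-9-chloro-6-methylnon-1-yne | C#CCCC[C@@H](C)CCCCl
F7 | step 6 | methyl (R)-10-chloro-7-methyldec-2-ynoate | COC(=O)C#CCCC[C@@H](C)CCCCl
F8 | step 6 | methyl (2Z,7R)-10-chloro-3,7-dimethyldec-2-enoate | COC(=O)/C=C(/C)CCC[C@@H](C)CCCCl
F9 | step 8 | 2-[(1R)-4-methylcyclohex-3-en-1-yl]propane-1,2-diol (C2 epimers) | CC1=CC[C@@H](CC1)C(C)(O)CO
F10 | step 8 | 1-[(1R)-4-methylcyclohex-3-en-1-yl]ethan-1-one | CC1=CC[C@@H](CC1)C(C)=O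
F11 | step 8 | (4Z,9R)-12-chloro-5,9-dimethyl-1-[(1R)-4-methylcyclohex-3-en-1-yl]dodec-4-en-1-one | O=C(CC/C=C(/C)CCC[C@@H](C)CCCCl)[C@H]1CC=C(C)CC1
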